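Count exchanges: each incoming ligand taken up puts out one leaving ligand, so in a closed flask the two together keep their charge. Reckon for green one plus incoming over leaving equivalents, 175 %: this is the leaving-ligand mark, the fraction of its own charge that leaving ligand reaches once the incoming ligand, as limiting reagent, is fully taken up. The same reckoning gives 225 % for red and 125 % for blue.

| setting | zeta | beta | gamma | red | blue | green |
|---|---|---|---|---|---|---|
| starting complex | 0.052 M | 0.052 M | 0.052 M | 0.052 M | 0.052 M | 0.052 M |
| incoming ligand | 0.47 equiv | 1 equiv | 2.2 equiv | 2.50 equiv | 0.500 equiv | 1.50 equiv |
| leaving ligand | 2 equiv | 2 equiv | 2 equiv | 2.00 equiv | 2.00 equiv | 2.00 equiv |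
| remark | run made earlier | run made earlier | run made earlier |  |  |  |
| time |  |  |  | 2.0 min | 2.0 min | 2.0 min |

| run | time / s | complex with one exchanged / % |
|---|---|---|
| zeta | 25.0 | 12.9 |
| zeta | 50.0 | 6.6 |
| zeta | 80.0 | 3.3 |
| zeta | 90.0 | 3.5 |
| zeta | 120 | 1.9 |
| beta | 10.0 | 22.6 |
| beta | 30.0 | 13.5 |
| beta | 60.0 | 5.5 |
| beta | 80.0 | 5.0 |
| beta | 120 | 3.7 |
| gamma | 10.0 | 19.9 |
| gamma | 30.0 | 8.6 |
| gamma | 60.0 | 3.8 |
| gamma | 80.0 | 2.8 |
| gamma | 120 | 0.9 |

(each reading ± 1 percentage point)



- which of these holds the largest part of the starting complex at the end of red (complex with two exchanged / complex with three exchanged / starting complex / complex with one exchanged / complex with four exchanged)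
- which of these holds the largest part of the starting complex at the end of blue (complex with two exchanged / complex with three exchanged / starting complex / complex with one exchanged / complex with four exchanged)
- which of these holds the largest part of the starting complex at the end of green (complex with two exchanged / complex with three exchanged / starting complex / complex with one exchanged / complex with four exchanged)
- final complex with one exchanged in green, as a percentage of the starting complex charged

Turn incoming ligand first. By hand, a sink of two exchanges per complex can take 25.0 % of the charge in blue and 75.0 % in green, while red pays for more than two per complex, so part of red must pass beyond complex with two exchanged. In the readings, complex with one exchanged at 120 s stands at 1.9 %, 3.7 % and 0.9 % in zeta, beta and gamma, with a scatter of 1 percentage point.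

Turn time next. By hand, nothing more can be exchanged past the mark. In beta, complex with one exchanged falls from 22.6 % at 10.0 s to 3.7 % at 120 s, so read 2.0 min as the tail.

Turn starting complex and leaving ligand last. By hand, concentration leaves the mark unchanged but may shift when it is reached, and leaving ligand rescales it. Zeta, beta and gamma hold these at 0.052 M and 2 equiv, so they show neither effect.

Commit to starting complex in blue, complex with two exchanged in green and red, and a green tail between 0.9 % and 3.7 %. The forecast gives complex with two exchanged in red, starting complex in blue, complex with two exchanged in green and 2.6 % for the green tail, holding “so bis-exchanged is the sink”.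

The flask gives starting complex in blue, complex with two exchanged in green and 2.43 % for the green tail, but complex with four exchanged in red, at 37.9 % against 31.0 % for complex with two exchanged.

    starting complex + complex with one exchanged → side product (k = 0.360 L mol⁻¹ s⁻¹)
    complex with one exchanged + incoming ligand → leaving ligand + complex with two exchanged (k = 3.30 L mol⁻¹ s⁻¹)
    complex with two exchanged + incoming ligand → leaving ligand + complex with three exchanged (k = 1.10 L mol⁻¹ s⁻¹)
    complex with one exchanged ⇌ isomer of the product (K = 13.0, k = 0.0240 s⁻¹)
    starting complex + incoming ligand → leaving ligand + complex with one exchanged (k = 2.00 L mol⁻¹ s⁻¹)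
    complex with three exchanged + incoming ligand → leaving ligand + complex with four exchanged (k = 6.10 L mol⁻¹ s⁻¹)

Green reads 175 % of leaving ligand at 2.00 min, on the mark of 175 %, with 0.020 % of its incoming ligand left. The green recipe with starting complex at 0.013 M reads 168 % at 2.00 min, below the same mark, with 9.1 % of its incoming ligand left. Green has not come to rest: at 20.0 min complex with two exchanged still reads 31.4 %, but starting complex falls from 17.4 % to 13.0 %, side product rises from 11.4 % to 20.2 %, isomer of the product falls from 21.7 % to 18.5 %, and complex with one exchanged reaches 1.30 %.

The readings come from a simulation for an exercise; the scatter is artificial.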